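The seven-membered enone ring A (C1 carbonyl, C2=C3 bearing the styryl group, C4, C5 with resorcinol ring B, C6 with catechol ring C, C7) is closed at C6–C7. The step exploits the para-oxygen of ring C, which lets C6 ionise as a quinone-methide-like benzylic cation, and C7, the α′-carbon of the C1 carbonyl. In the precursor, a 2-alkylidene-tetrahydrofuran, the C6–O bond is both leaving group and enol-ether oxygen of a siloxydiene. A Lewis-acid-triggered vinylogous O→C shift contracts the oxacycle onto C7, sets C6 trans to C5 and delivers a regiodefined vinylogous silyl ester for Stork–Danheiser styrylation. C5 comes from a dynamic kinetic ketone hydrogenation.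

Key step: step 6

Remark: the labels C1–C7 of ring A are kept for the same carbons in every intermediate; all four phenols are carried as methyl ethers (an assumed protecting-group choice).

Step 1
Reactants: 1 3′,4′-dimethoxyacetophenone; 2 1-bromo-3,5-dimethoxybenzene
Product: 3 1-(3,4-dimethoxyphenyl)-2-(3,5-dimethoxyphenyl)ethan-1-one
Conditions: Pd2(dba)3 (1.5 mol%), Xantphos (3.6 mol%), NaOtBu (1.3 equiv), THF, 70 °C
Reagents that add atoms: none
Why: Buchwald–Hartwig-type palladium-catalysed α-arylation of an aryl methyl ketone enolate, for which wide-bite-angle bisphosphines favour monoarylation, should join ring B to the future C5 next to the C6 carbonyl that carries ring C; no stereocentre is formed.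

Step 2
Reactants: 3 1-(3,4-dimethoxyphenyl)-2-(3,5-dimethoxyphenyl)ethan-1-one; 4 propargyl bromide
Product: 5 rac-1-(3,4-dimethoxyphenyl)-2-(3,5-dimethoxyphenyl)pent-4-yn-1-one
Conditions: NaH (1.05 equiv), THF, 0 °C; then 4 (1.1 equiv), 0 → 23 °C
Reagents that add atoms: none
Why: SN2 C-alkylation of the stabilised sodium enolate of the deoxybenzoin with a propargylic halide should attach C4 and the alkyne carbons C3 and C2, the new C5 stereocentre arising as a base-labile racemate that is corrected in step 3.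

Step 3
Reactants: 5 rac-1-(3,4-dimethoxyphenyl)-2-(3,5-dimethoxyphenyl)pent-4-yn-1-one
Product: 6 (1R,2R)-1-(3,4-dimethoxyphenyl)-2-(3,5-dimethoxyphenyl)pent-4-yn-1-ol
Conditions: trans-RuCl2[(S)-xylbinap][(S)-daipen] (0.5 mol%), KOtBu (5 mol%), i-PrOH, H2 (8 atm), 25 °C
Reagents that add atoms: none
Why: Noyori asymmetric hydrogenation with dynamic kinetic resolution, in which the α-aryl ketone racemises through its enolate while the catalyst (which leaves C≡C bonds alone and gives (R)-1-arylalkanols with this ligand pairing) reduces the (R)-ketone through the matched Felkin–Anh transition state, should set C5 as required together with a syn C6 carbinol (the C6 configuration is erased in step 6, so the enantiomeric catalyst would be used should the matched pair prove to be the anti-Felkin one).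

Step 4
Reactants: 6 (1R,2R)-1-(3,4-dimethoxyphenyl)-2-(3,5-dimethoxyphenyl)pent-4-yn-1-ol; 7 N-methoxy-N-methylacetamide
Product: 9 (1E)-1-[(4R,5R)-5-(3,4-dimethoxyphenyl)-4-(3,5-dimethoxyphenyl)oxolan-2-ylidene]propan-2-one, via hydroxy ynone 8 (not isolated)
Conditions: n-BuLi (2.05 equiv), THF, −78 °C; 7 (1.2 equiv), −78 → 0 °C; aq. NH4Cl; then DBU (10 mol%), CH2Cl2, 23 °C
Reagents that add atoms: none
Why: Weinreb acylation of the lithium acetylide (the lithium alkoxide is inert) should give the ynone, whose C6 hydroxyl then adds to C3 in a base-catalysed 5-exo-dig oxa-Michael cyclisation, DBU equilibrating the push–pull alkene to the more stable E isomer in which C1 lies cis to C4; no new stereocentre is formed.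

Step 5
Reactants: 9 (1E)-1-[(4R,5R)-5-(3,4-dimethoxyphenyl)-4-(3,5-dimethoxyphenyl)oxolan-2-ylidene]propan-2-one
Product: 10 (2R,3R,5E)-2-(3,4-dimethoxyphenyl)-3-(3,5-dimethoxyphenyl)-5-[2-(triisopropylsilyloxy)prop-2-en-1-ylidene]oxolane
Conditions: LiN(iPr)2 (1.1 equiv), THF, −78 °C; TIPSOTf (1.2 equiv), −78 °C
Reagents that add atoms: triisopropylsilyl trifluoromethanesulfonate (TIPSOTf), CC(C)[Si](C(C)C)(C(C)C)OS(=O)(=O)C(F)(F)F
Why: Kinetic α′-deprotonation of a vinylogous ester at its acetyl methyl group (Stork–Danheiser regiochemistry) followed by O-silylation of the cross-conjugated enolate should give a Danishefsky-type 1-alkoxy-3-siloxydiene whose terminal carbon is C7; no stereocentre is affected.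

Step 6
Reactants: 10 (2R,3R,5E)-2-(3,4-dimethoxyphenyl)-3-(3,5-dimethoxyphenyl)-5-[2-(triisopropylsilyloxy)prop-2-en-1-ylidene]oxolane
Product: 11 (5S,6S)-5-(3,4-dimethoxyphenyl)-6-(3,5-dimethoxyphenyl)-3-(triisopropylsilyloxy)cyclohept-2-en-1-one
Conditions: Me2AlCl (1.2 equiv), CH2Cl2 (0.01 M), −78 → −30 °C; then sat. aq. NaHCO3
Reagents that add atoms: none
Why: Proposed new method: Me2AlCl should bind the ring oxygen of 10 and ionise the benzylic C6–O bond, helped by the para-methoxy group of ring C, to a tethered ion pair of a quinone-methide-like C6 cation and an aluminium dienolate, whose terminal carbon C7 then attacks C6 to give directly the aluminium-bound vinylogous silyl ester 11. The closest known reaction types are the Petasis–Ferrier rearrangement and the Lewis-acid-promoted 1,3-O→C shift of benzyl vinyl ethers, extended here vinylogously to a formal 1,5-shift, together with Mukaiyama-type SN1 benzylation of siloxydienes. Ring A closes at C6–C7 in a 7-(enolendo)-exo-trig mode while the oxolane opens, whereas the competing 1,3-shift to C2 would need a disfavoured 5-(enolendo)-exo-trig closure. The new C6 stereocentre is controlled by C5: allylic 1,3-strain holds the C5–H bond in the plane of the cation, C7 arrives through the C4 tether on the face anti to ring B, and both aryl groups end pseudo-equatorial and trans, while C5 itself is untouched and the former C6–O configuration is irrelevant. The step needs attack by C7 in preference to C2, to degenerate O-recombination and to loss of the C5 proton, and this should be secured by the large terminal coefficient of the dienolate, the ring-closure preference above, high dilution and the aprotic, proton-scavenging aluminium reagent, which also leaves the bulky silyl group on the C1 oxygen so that C3=O and C1–OSi stay differentiated.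

Step 7
Reactants: 11 (5S,6S)-5-(3,4-dimethoxyphenyl)-6-(3,5-dimethoxyphenyl)-3-(triisopropylsilyloxy)cyclohept-2-en-1-one; 12 (E)-β-bromostyrene
Product: 14 (5S,6S)-6-(3,4-dimethoxyphenyl)-5-(3,5-dimethoxyphenyl)-3-[(E)-2-phenylethenyl]cyclohept-2-en-1-one, via tertiary allylic alcohol 13 (not isolated)
Conditions: 12 (1.5 equiv), t-BuLi (3.0 equiv), Et2O, −78 °C; CeCl3 (1.6 equiv), THF, −78 °C; then 11, −78 → 0 °C; then 1 M HCl, THF, 23 °C
Reagents that add atoms: none
Why: In this Stork–Danheiser sequence the (E)-alkenylcerium reagent (geometry retained in the bromine–lithium exchange) should add 1,2 to the C3 carbonyl of the vinylogous silyl ester, and acid then ionises the tertiary allylic alcohol and hydrolyses the silyl enol ether to leave the carbonyl at C1 and the styryl-substituted C2=C3 bond; the carbinol centre of 13 is destroyed and C5 and C6, neither of which is enolisable, are untouched.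

Step 8
Reactants: 14 (5S,6S)-6-(3,4-dimethoxyphenyl)-5-(3,5-dimethoxyphenyl)-3-[(E)-2-phenylethenyl]cyclohept-2-en-1-one
Product: 15 (5S,6S)-6-(3,4-dihydroxyphenyl)-5-(3,5-dihydroxyphenyl)-3-[(E)-2-phenylethenyl]cyclohept-2-en-1-one
Conditions: BBr3 (10 equiv), CH2Cl2, −78 → 0 °C; then ice-water
Reagents that add atoms: none
Why: Lewis-acid cleavage of the four aryl methyl ethers with BBr3, the standard deprotection of methylated stilbenoids and chalcones, should release rings B and C without touching the dienone or the two stereocentres, neither of which is α to the carbonyl.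

Compound list
1 | 3′,4′-dimethoxyacetophenone | CC(=O)c1ccc(OC)c(OC)c1 | starting material
2 | 1-bromo-3,5-dimethoxybenzene | COc1cc(Br)cc(OC)c1 | starting material
3 | 1-(3,4-dimethoxyphenyl)-2-(3,5-dimethoxyphenyl)ethan-1-one | COc1cc(CC(=O)c2ccc(OC)c(OC)c2)cc(OC)c1 | intermediate
4 | propargyl bromide (3-bromoprop-1-yne) | C#CCBr | starting material
5 | rac-1-(3,4-dimethoxyphenyl)-2-(3,5-dimethoxyphenyl)pent-4-yn-1-one | C#CCC(c1cc(OC)cc(OC)c1)C(=O)c1ccc(OC)c(OC)c1 | intermediate
6 | (1R,2R)-1-(3,4-dimethoxyphenyl)-2-(3,5-dimethoxyphenyl)pent-4-yn-1-ol | C#CC[C@H](c1cc(OC)cc(OC)c1)[C@@H](O)c1ccc(OC)c(OC)c1 | intermediate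
7 | N-methoxy-N-methylacetamide | CC(=O)N(C)OC | starting material
8 | (6R,7R)-7-(3,4-dimethoxyphenyl)-6-(3,5-dimethoxyphenyl)-7-hydroxyhept-3-yn-2-one (hydroxy ynone, not isolated) | CC(=O)C#CC[C@H](c1cc(OC)cc(OC)c1)[C@@H](O)c1ccc(OC)c(OC)c1 | intermediate
9 | (1E)-1-[(4R,5R)-5-(3,4-dimethoxyphenyl)-4-(3,5-dimethoxyphenyl)oxolan-2-ylidene]propan-2-one (cis-4,5-diaryl) | CC(=O)/C=C1\C[C@H](c2cc(OC)cc(OC)c2)[C@H](c2ccc(OC)c(OC)c2)O1 | intermediate
10 | (2R,3R,5E)-2-(3,4-dimethoxyphenyl)-3-(3,5-dimethoxyphenyl)-5-[2-(triisopropylsilyloxy)prop-2-en-1-ylidene]oxolane | C=C(O[Si](C(C)C)(C(C)C)C(C)C)/C=C1\C[C@H](c2cc(OC)cc(OC)c2)[C@H](c2ccc(OC)c(OC)c2)O1 | intermediate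
11 | (5S,6S)-5-(3,4-dimethoxyphenyl)-6-(3,5-dimethoxyphenyl)-3-(triisopropylsilyloxy)cyclohept-2-en-1-one (trans-5,6-diaryl) | O=C1C=C(O[Si](C(C)C)(C(C)C)C(C)C)C[C@H](c2ccc(OC)c(OC)c2)[C@@H](c2cc(OC)cc(OC)c2)C1 | intermediate
12 | (E)-β-bromostyrene | Br/C=C/c1ccccc1 | starting material
13 | (5S,6S)-5-(3,4-dimethoxyphenyl)-6-(3,5-dimethoxyphenyl)-1-[(E)-2-phenylethenyl]-3-(triisopropylsilyloxy)cyclohept-2-en-1-ol (both C1 epimers, not isolated) | OC1(/C=C/c2ccccc2)C=C(O[Si](C(C)C)(C(C)C)C(C)C)C[C@H](c2ccc(OC)c(OC)c2)[C@@H](c2cc(OC)cc(OC)c2)C1 | intermediate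
14 | (5S,6S)-6-(3,4-dimethoxyphenyl)-5-(3,5-dimethoxyphenyl)-3-[(E)-2-phenylethenyl]cyclohept-2-en-1-one | O=C1C=C(/C=C/c2ccccc2)C[C@H](c2cc(OC)cc(OC)c2)[C@@H](c2ccc(OC)c(OC)c2)C1 | intermediate
15 | (5S,6S)-6-(3,4-dihydroxyphenyl)-5-(3,5-dihydroxyphenyl)-3-[(E)-2-phenylethenyl]cyclohept-2-en-1-one (trans-5,6-diaryl) | O=C1C=C(/C=C/c2ccccc2)C[C@H](c2cc(O)cc(O)c2)[C@@H](c2ccc(O)c(O)c2)C1 | target

Total step count: 8. Longest linear sequence: 8 steps (from 1 and 2 to 15).

Steps most likely to fail

Step 6 (proposed new method). The ion pair may collapse at C2 or back at oxygen, the cation may lose the C5 proton to give a stilbene, or intermolecular silyl transfer may scramble the C1 and C3 oxygens. The fallback uses known chemistry, sets out from 6 and comes back to the route at 14. It installs the styryl group before ring closure and closes the same C6–C7 bond by an intramolecular Mukaiyama-type SN1 benzylation. Silylation of 6 (TBSCl, imidazole, DMF) would give the tert-butyldimethylsilyl ether F1. Deprotonation with n-BuLi and acylation with 7 would give the silyloxy ynone F2. Copper-catalysed syn-hydroalkenylation with (E)-styrylboronic acid (CuOAc cat., MeOH, 25 °C) would place the acetyl group cis to C4 and give the (3E,5E)-dienone F3. Kinetic enolisation and silylation (LiN(iPr)2, then TBSOTf, THF, −78 °C) would give the bis-silyl siloxytriene F4. BF3·OEt2 with 2,6-di-tert-butylpyridine in CH2Cl2 at −78 °C should then ionise the benzylic silyl ether and let C7 of the enol silane close ring A, giving 14 after loss of both silyl groups.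

Step 3. Racemisation of the ketone may be too slow, the catalyst and the Felkin preference may be mismatched so that C5 is formed with low enantiomeric purity, or base may cycloisomerise the α-propargyl ketone to a furan. The fallback is a classical resolution that sets out from 5 and comes back at 6. Reduction with NaBH4 (MeOH, −20 °C, Felkin–Anh control) would give the racemic syn alcohol F5. Esterification with (S)-2-methoxy-2-phenylacetic acid (DCC, DMAP) and chromatographic separation of the two diastereomers would give the (S)-O-methylmandelate F6 of the (1R,2R) alcohol. Hydrolysis (LiOH, THF/H2O) should then return 6.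

Step 7. The organometallic may attack silicon or deprotonate C4 of the vinylogous silyl ester instead of adding to the carbonyl. The fallback replaces carbonyl addition by cross-coupling, sets out from 11 and comes back at 14. Kinetic α′-deprotonation of 11 at C4 (LiN(iPr)2, THF, −78 °C) and O-triflation with PhNTf2 would give the dienyl triflate F7. Suzuki–Miyaura coupling with (E)-styrylboronic acid (Pd(PPh3)4, K3PO4, dioxane/H2O, 60 °C) would give the styryl silyl dienol ether F8. Dilute HCl in THF should then hydrolyse the enol ether and move the double bond into conjugation to give 14.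

Further compounds
F1 | step 6 | tert-butyl{[(1R,2R)-1-(3,4-dimethoxyphenyl)-2-(3,5-dimethoxyphenyl)pent-4-yn-1-yl]oxy}dimethylsilane | C#CC[C@H](c1cc(OC)cc(OC)c1)[C@@H](O[Si](C)(C)C(C)(C)C)c1ccc(OC)c(OC)c1
F2 | step 6 | (6R,7R)-7-(tert-butyldimethylsilyloxy)-7-(3,4-dimethoxyphenyl)-6-(3,5-dimethoxyphenyl)hept-3-yn-2-one | CC(=O)C#CC[C@H](c1cc(OC)cc(OC)c1)[C@@H](O[Si](C)(C)C(C)(C)C)c1ccc(OC)c(OC)c1
F3 | step 6 | (3E,5E)-4-[(2R,3R)-3-(tert-butyldimethylsilyloxy)-3-(3,4-dimethoxyphenyl)-2-(3,5-dimethoxyphenyl)propyl]-6-phenylhexa-3,5-dien-2-one | CC(=O)/C=C(/C=C/c1ccccc1)C[C@H](c1cc(OC)cc(OC)c1)[C@@H](O[Si](C)(C)C(C)(C)C)c1ccc(OC)c(OC)c1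
F4 | step 6 | tert-butyl({(3E,5E)-4-[(2R,3R)-3-(tert-butyldimethylsilyloxy)-3-(3,4-dimethoxyphenyl)-2-(3,5-dimethoxyphenyl)propyl]-6-phenylhexa-1,3,5-trien-2-yl}oxy)dimethylsilane | C=C(O[Si](C)(C)C(C)(C)C)/C=C(/C=C/c1ccccc1)C[C@H](c1cc(OC)cc(OC)c1)[C@@H](O[Si](C)(C)C(C)(C)C)c1ccc(OC)c(OC)c1
F5 | step 3 | rac-(1R,2R)-1-(3,4-dimethoxyphenyl)-2-(3,5-dimethoxyphenyl)pent-4-yn-1-ol (racemic syn alcohol, both enantiomers written) | C#CC[C@H](c1cc(OC)cc(OC)c1)[C@@H](O)c1ccc(OC)c(OC)c1.C#CC[C@@H](c1cc(OC)cc(OC)c1)[C@H](O)c1ccc(OC)c(OC)c1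
F6 | step 3 | (1R,2R)-1-(3,4-dimethoxyphenyl)-2-(3,5-dimethoxyphenyl)pent-4-yn-1-yl (2S)-2-methoxy-2-phenylacetate | C#CC[C@H](c1cc(OC)cc(OC)c1)[C@@H](OC(=O)[C@@H](OC)c1ccccc1)c1ccc(OC)c(OC)c1
F7 | step 7 | (5R,6S)-6-(3,4-dimethoxyphenyl)-5-(3,5-dimethoxyphenyl)-1-(triisopropylsilyloxy)cyclohepta-1,3-dien-3-yl trifluoromethanesulfonate | CC(C)[Si](OC1=CC(OS(=O)(=O)C(F)(F)F)=C[C@H](c2cc(OC)cc(OC)c2)[C@@H](c2ccc(OC)c(OC)c2)C1)(C(C)C)C(C)C
F8 | step 7 | triisopropyl({(5S,6S)-6-(3,4-dimethoxyphenyl)-5-(3,5-dimethoxyphenyl)-3-[(E)-2-phenylethenyl]cyclohepta-1,3-dien-1-yl}oxy)silane | CC(C)[Si](OC1=CC(/C=C/c2ccccc2)=C[C@H](c2cc(OC)cc(OC)c2)[C@@H](c2ccc(OC)c(OC)c2)C1)(C(C)C)C(C)C
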